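Cuts: C9–C11 (ring-B enol triflate plus an alkylborane that carries C11–C16 with the E-alkene in place). C6–OH goes back to a C6 ketone and this to the γ-CH2 of a ring-B enone. In ring A: O3–acyl, C3–C4 (next line), C19=C4 (metathesis), C3–C19 (vinyl addition), C10–C1 and C10–C20 (enolate alkylations).
Enabling feature: in ring A the quaternary C4 carries C19 next to the oxygenated C3, so O3–C3–C4–C19–O is a reduced β-acyloxy aldehyde. Moving C3 from C4 back to C19 gives a seven-membered ring C10–C1–C2–C3–C19–C4–C5 with a C19,C4-epoxide trans to the C3 ester.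
Forward: ring B is bought as (R)-carvone (C5–C10, C17, C4, C18). C20 and C1–C3 are added, and the seven-membered ring is closed onto the isopropenyl group, epoxidised, esterified and contracted to ring A. Ring B is then oxidised at C6, turned into the C9 triflate and joined to the side chain.
Stereochemistry: C5 comes from carvone, and C10 from alkylation anti to the isopropenyl group. The C3 carbinol is set by a ligand-controlled vinylzinc addition, steers the epoxide to the β face, and is then inverted to 3α in the Mitsunobu esterification. C4 is set by stereospecific inversion in the 1,2-shift, C6 by α-face hydride attack, and C13=C14 by syn-carbocupration.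

Key step: step 8

Remark: labdane numbering is used for all intermediates (ring B = C5–C10, C17 on C8, C20 on C10, C18 = methyl on C4, C19 = the carbon that ends as CH2OH), and α/β refer to the usual drawing with C20 β.

Step 1
Reactants: 1 (R)-(−)-carvone
Product: 3 6-methylcarvone (C10 epimers), via lithium dienolate 2 (not isolated)
Conditions: LiN(i-Pr)2 (LDA), THF, −78 °C; MeI, −78 → 0 °C
Reagents that add atoms: iodomethane, CI; LDA, [Li+].CC(C)[N-]C(C)C (lithium in 2 only)
Why: Kinetic α′-deprotonation gives the cross-conjugated dienolate, which is C-methylated (enolate alkylation); the new centre is planarised again in step 2, so its configuration does not matter.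

Step 2
Reactants: 3 6-methylcarvone
Product: 5 propargyl ketone (C20 β and C1 α on C10; 5α-H), via lithium dienolate 4 (not isolated)
Conditions: LiN(i-Pr)2, THF/DMPU, −78 → −10 °C; propargyl bromide, −78 °C → rt
Reagents that add atoms: propargyl bromide, C#CCBr; LDA, [Li+].CC(C)[N-]C(C)C (lithium in 4 only)
Why: Enolate alkylation with a reactive propargylic halide, in which the electrophile should approach the tetrasubstituted dienolate anti to the neighbouring C5 isopropenyl group and so set the quaternary C10 (C1 trans, C20 cis to the isopropenyl group).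

Step 3
Reactants: 5 propargyl ketone
Product: 6 keto aldehyde (C10–CH2CH2CHO)
Conditions: [CpRu(MeCN)3]PF6 (5 mol %) premixed with 5,5′-bis(trifluoromethyl)-2,2′-bipyridine (5 mol %), NMP/H2O, 25 °C
Reagents that add atoms: water, O
Why: Ruthenium-vinylidene anti-Markovnikov hydration of a terminal alkyne, which should leave the enone and the 1,1-disubstituted alkene alone because the chelating bipyridine leaves only one free site on ruthenium and so blocks enyne cycloisomerisation.

Step 4
Reactants: 6 keto aldehyde
Product: 7 (3S)-allylic alcohol (C10–CH2CH2CH(OH)CH=CH2)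
Conditions: Zn(CH=CH2)2 [from CH2=CHMgBr and ZnCl2, Et2O, dioxane, filtration], (2R)-(+)-3-exo-morpholinoisoborneol (10 mol %), toluene, −20 → 0 °C; H2O
Reagents that add atoms: divinylzinc, C=C[Zn]C=C
Why: Amino alcohol-catalysed enantioselective addition of a vinylzinc reagent to an aldehyde, in which the ligand enantiomer is chosen for Re-face delivery and sets (3S) far from the resident centres, while the hindered enone is inert to organozinc reagents.

Step 5
Reactants: 7 (3S)-allylic alcohol
Product: 8 trans-fused 6-7 bicyclic cycloheptenol (seven-membered ring C10–C1–C2–C3(β-OH)–C19H=C4(CH3)–C5; ring B 8-methyl-7-en-9-one)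
Conditions: second-generation Grubbs catalyst RuCl2(=CHPh)(PCy3)(SIMes) (5 mol %), 1,4-benzoquinone (10 mol %), CH2Cl2 (high dilution), reflux
Reagents that add atoms: none
Why: Ring-closing metathesis of a terminal vinyl group with the isopropenyl group, both held trans-diequatorial on ring B, should close the trisubstituted cycloheptene, since the electron-poor trisubstituted enone alkene does not take part.

Step 6
Reactants: 8 bicyclic cycloheptenol
Product: 9 cis-epoxy alcohol (3β-OH; C19,C4-epoxide β)
Conditions: VO(acac)2 (3 mol %), t-BuOOH (decane), CH2Cl2, 0 °C → rt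
Reagents that add atoms: tert-butyl hydroperoxide, CC(C)(C)OO
Why: Hydroxyl-directed vanadium-catalysed epoxidation of a cyclic allylic alcohol delivers oxygen syn to the 3β-OH, sets C4 and C19 on the β face against the steric bias of C20, and does not touch the electron-poor enone alkene.

Step 7
Reactants: 9 cis-epoxy alcohol
Product: 10 trans-epoxy isovalerate (3α-O-isovaleryl; epoxide β)
Conditions: isovaleric acid, PPh3, DIAD, THF, 0 °C → rt
Reagents that add atoms: isovaleric acid, CC(C)CC(=O)O
Why: Mitsunobu esterification, in which SN2 displacement from the open α face inverts C3 to the configuration of the target, installs the final ester and places it trans to the epoxide as step 8 requires.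

Step 8
Reactants: 10 trans-epoxy isovalerate
Product: 11 trans-decalin aldehyde (3α-O-isovaleryl; C4 with α-CH3 and β-CHO; 7-en-9-one)
Conditions: BF3·OEt2 (2.5 equiv), CH2Cl2, −78 → −30 °C; aq. NaHCO3
Reagents that add atoms: none
Why: BF3 binds the epoxide oxygen, the C4–O bond (tertiary carbon, remote from the electron-withdrawing ester) lengthens, and C3 shifts with its bonding pair from C19 to C4 on the α face, anti to the leaving oxygen, while C19 becomes the aldehyde carbon. The closest known reaction type is the Lewis acid-promoted semipinacol-type rearrangement of cyclic trans-2,3-epoxy esters (and of 2,3-epoxy silyl ethers) to β-acyloxy (β-silyloxy) carbonyl compounds with ring contraction. Ring A is therefore closed not by an exo or endo cyclisation but by a suprafacial 1,2-alkyl shift that expels C19 from the seven-membered ring and leaves the six-membered ring C10–C1–C2–C3–C4–C5 trans-fused to ring B. C4 is the only new stereocentre and is fixed by the β-epoxide through inversion (C19 β and axial, C18 α and equatorial); C3 migrates with retention, so the 3α-ester is kept, and C5 and C10 are not touched. The step needs cleavage of C4–O and not C19–O, shift of C3 and not of the hydrogen atoms on C19 or C5, and no capture of C4 by the ester carbonyl. The ester inductively shuts off ionisation at C19, only a shift from the oxygen-bearing C19 ends in a carbonyl group, the trans ester lets the C19–C3 bond swing antiperiplanar to C4–O as the flexible seven-membered ring relaxes to a chair cyclohexane, and low temperature in a non-nucleophilic solvent disfavours the dioxanylium and bimolecular pathways.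

Step 9
Reactants: 11 trans-decalin aldehyde
Product: 12 primary alcohol (19-OH)
Conditions: NaBH4, MeOH/CH2Cl2, −40 °C
Reagents that add atoms: none
Why: Chemoselective borohydride reduction, since the aldehyde is far more electrophilic than the C9 enone flanked by C10 and C17, and the trans-diaxial O3/C19 arrangement leaves no path for acyl migration.

Step 10
Reactants: 12 primary alcohol
Product: 13 TBS ether
Conditions: TBSCl, imidazole, DMAP (cat.), DMF, 40 °C
Reagents that add atoms: tert-butyldimethylsilyl chloride, CC(C)(C)[Si](C)(C)Cl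
Why: Standard silylation of the only free hydroxyl group, which prevents hemiketal formation with the coming C6 ketone and O-triflation in step 12.

Step 11
Reactants: 13 TBS ether
Product: 14 7-ene-6,9-dione
Conditions: Pd(OH)2/C (5 mol %), t-BuOOH (5 equiv), K2CO3 (0.25 equiv), CH2Cl2, 4 °C → rt
Reagents that add atoms: tert-butyl hydroperoxide, CC(C)(C)OO
Why: Palladium/tert-butylperoxy radical γ-C–H oxidation of an α,β-enone to the 2-ene-1,4-dione, for which C6 is the only γ-CH2 and no other alkene is left in the molecule, while C5, now α to a ketone, already has the more stable trans-decalin configuration.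

Step 12
Reactants: 14 7-ene-6,9-dione
Product: 16 6-keto C9 enol triflate (C8=C9), via lithium enolate 15 (not isolated)
Conditions: LiBH(s-Bu)3 (1.0 equiv), THF, −78 °C; Comins' reagent, −78 → −20 °C
Reagents that add atoms: Comins' reagent, FC(F)(F)S(=O)(=O)N(c1ccc(Cl)cn1)S(=O)(=O)C(F)(F)F; lithium tri-sec-butylborohydride, [Li+].CCC(C)[BH-](C(C)CC)C(C)CC (lithium in 15 only)
Why: Conjugate reduction with enolate trapping, in which the bulky hydride should add to C7, the hydrogen-bearing β-carbon of the C9 enone, and not to the methyl-bearing C8, so that the C9 enolate forms regiospecifically and is O-triflated with the tetrasubstituted C8=C9 alkene in place and the C6 ketone left.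

Step 13
Reactants: 16 6-keto C9 enol triflate
Product: 17 6β-hydroxy enol triflate
Conditions: NaBH4, MeOH/THF, −20 °C
Reagents that add atoms: none
Why: Substrate-controlled ketone reduction, in which C20 and the axial C19H2OTBS group block the β face, so hydride should come from the α face and give the axial 6β-alcohol, while the vinyl triflate, ester and silyl ether are inert.

Step 14
Reactants: 18 but-2-ynoic acid
Product: 19 2-(trimethylsilyl)ethyl but-2-ynoate
Conditions: 2-(trimethylsilyl)ethanol, DCC, DMAP (cat.), CH2Cl2, 0 °C → rt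
Reagents that add atoms: 2-(trimethylsilyl)ethanol, C[Si](C)(C)CCO
Why: Steglich esterification gives an ester that fluoride removes at the end without touching the isovalerate.

Step 15
Reactants: 19 2-(trimethylsilyl)ethyl but-2-ynoate
Product: 20 2-(trimethylsilyl)ethyl (2E)-3-methylpenta-2,4-dienoate
Conditions: CH2=CHMgBr (2 equiv), CuI (1 equiv), THF, −40 °C; 19, −78 °C; sat. aq. NH4Cl at −78 °C
Reagents that add atoms: vinylmagnesium bromide, C=C[Mg]Br
Why: syn-Carbocupration of an alkynoate followed by protonation with retention at low temperature places vinyl and H cis, that is the vinyl group trans to the ester, which is the E geometry of C13=C14.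

Step 16
Reactants: 17 6β-hydroxy enol triflate; 20 2-(trimethylsilyl)ethyl (2E)-3-methylpenta-2,4-dienoate
Product: 22 protected target (19-OTBS; C15 trimethylsilylethyl ester), via alkylborane 21 (not isolated)
Conditions: 20, 9-BBN-H, THF, 0 °C → rt; then 17, Pd(dppf)Cl2 (10 mol %), AsPh3, Cs2CO3, DMF/H2O, 50 °C
Reagents that add atoms: 9-borabicyclo[3.3.1]nonane, B1C2CCCC1CCC2 (boron and its ring in 21 only)
Why: Terminal-selective hydroboration of the monosubstituted alkene of the dienoate followed by B-alkyl Suzuki–Miyaura coupling forms C9–C11 with retention of both alkene geometries, and the free 6β-OH, the esters and the silyl ether tolerate the mild carbonate base.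

Step 17
Reactants: 22 protected target
Product: 23 target, 3α-isovaleryloxy-6β,19-dihydroxylabda-8,13E-dien-15-oic acid
Conditions: Bu4NF (5 equiv), THF, 0 °C → rt; aqueous work-up at pH 4
Reagents that add atoms: none
Why: Fluoride-induced desilylation of the TBS ether and β-elimination of the trimethylsilylethyl ester free both groups in one operation, and the hindered axial isovalerate should stay because O19 lies anti to O3 and O6 is remote.

Compound list
1 | (R)-(−)-carvone | CC1=CC[C@H](CC1=O)C(C)=C | starting material
2 | lithium cross-conjugated dienolate of carvone | CC1=CC[C@@H](C(C)=C)C=C1[O-].[Li+] | intermediate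
3 | (5R)-2,6-dimethyl-5-(prop-1-en-2-yl)cyclohex-2-en-1-one (6-methylcarvone, epimers at the methyl-bearing carbon) | CC1=CC[C@@H](C(C)=C)C(C)C1=O | intermediate
4 | lithium dienolate of 6-methylcarvone | CC1=CC[C@@H](C(C)=C)C(C)=C1[O-].[Li+] | intermediate
5 | (5S,6S)-2,6-dimethyl-5-(prop-1-en-2-yl)-6-(prop-2-yn-1-yl)cyclohex-2-en-1-one | CC1=CC[C@@H](C(C)=C)[C@](C)(CC#C)C1=O | intermediate
6 | keto aldehyde, propargyl group of 5 turned into CH2CH2CHO | CC1=CC[C@@H](C(C)=C)[C@](C)(CCC=O)C1=O | intermediate
7 | (3S)-allylic alcohol, side chain CH2CH2CH(OH)CH=CH2 | CC1=CC[C@@H](C(C)=C)[C@](C)(CC[C@H](O)C=C)C1=O | intermediate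
8 | trans-fused 6-7 bicyclic cycloheptenol, 3β-OH, C19=C4, 5α-H, 10β-CH3 | CC1=CC[C@H]2C(C)=C[C@@H](O)CC[C@]2(C)C1=O | intermediate
9 | cis-epoxy alcohol, 3β-OH, C19,C4-β-epoxide | CC1=CC[C@H]2[C@@]3(C)O[C@H]3[C@@H](O)CC[C@]2(C)C1=O | intermediate
10 | trans-epoxy isovalerate, 3α-ester, C19,C4-β-epoxide | CC1=CC[C@H]2[C@@]3(C)O[C@H]3[C@H](OC(=O)CC(C)C)CC[C@]2(C)C1=O | intermediate
11 | trans-decalin aldehyde, 3α-ester, 4α-CH3, 4β-CHO | CC1=CC[C@H]2[C@@](C)(C=O)[C@H](OC(=O)CC(C)C)CC[C@]2(C)C1=O | intermediate
12 | 19-alcohol | CC1=CC[C@H]2[C@@](C)(CO)[C@H](OC(=O)CC(C)C)CC[C@]2(C)C1=O | intermediate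
13 | 19-TBS ether | CC1=CC[C@H]2[C@@](C)(CO[Si](C)(C)C(C)(C)C)[C@H](OC(=O)CC(C)C)CC[C@]2(C)C1=O | intermediate
14 | 7-ene-6,9-dione | CC1=CC(=O)[C@H]2[C@@](C)(CO[Si](C)(C)C(C)(C)C)[C@H](OC(=O)CC(C)C)CC[C@]2(C)C1=O | intermediate
15 | lithium C9 enolate of the 6,9-dione | CC1=C([O-])[C@@]2(C)CC[C@@H](OC(=O)CC(C)C)[C@](C)(CO[Si](C)(C)C(C)(C)C)[C@@H]2C(=O)C1.[Li+] | intermediate
16 | 6-keto C9 enol triflate | CC1=C(OS(=O)(=O)C(F)(F)F)[C@@]2(C)CC[C@@H](OC(=O)CC(C)C)[C@](C)(CO[Si](C)(C)C(C)(C)C)[C@@H]2C(=O)C1 | intermediate
17 | 6β-hydroxy C9 enol triflate | CC1=C(OS(=O)(=O)C(F)(F)F)[C@@]2(C)CC[C@@H](OC(=O)CC(C)C)[C@](C)(CO[Si](C)(C)C(C)(C)C)[C@@H]2[C@H](O)C1 | intermediate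
18 | but-2-ynoic acid | CC#CC(=O)O | starting material
19 | 2-(trimethylsilyl)ethyl but-2-ynoate | CC#CC(=O)OCC[Si](C)(C)C | intermediate
20 | 2-(trimethylsilyl)ethyl (2E)-3-methylpenta-2,4-dienoate | C=C/C(C)=C/C(=O)OCC[Si](C)(C)C | intermediate
21 | B-alkyl-9-BBN of 20 (boron on the terminal carbon) | B1(C2CCCC1CCC2)CC/C(C)=C/C(=O)OCC[Si](C)(C)C | intermediate
22 | protected target, 19-OTBS, C15 2-(trimethylsilyl)ethyl ester | CC1=C(CC/C(C)=C/C(=O)OCC[Si](C)(C)C)[C@@]2(C)CC[C@@H](OC(=O)CC(C)C)[C@](C)(CO[Si](C)(C)C(C)(C)C)[C@@H]2[C@H](O)C1 | intermediate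
23 | 3α-isovaleryloxy-6β,19-dihydroxylabda-8,13E-dien-15-oic acid (CNP0274836.1) | CC1=C(CC/C(C)=C/C(=O)O)[C@@]2(C)CC[C@@H](OC(=O)CC(C)C)[C@](C)(CO)[C@@H]2[C@H](O)C1 | target

Total step count: 17. Longest linear sequence: 15 (steps 1–13, 16, 17).

Steps most likely to fail

Step 8. A hydride shift from C19 (which keeps the seven-membered ring) or capture of the developing C4 cation by the ester carbonyl may outrun the shift of the ester-bearing C3.
- The fallback sets out from 9 and comes back at 13.
- Dess–Martin oxidation of 9 gives the α,β-epoxy ketone F1.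
- With BF3·OEt2 the acyl carbon C3, a much better migrating group than hydrogen, moves from C19 to C4. This is the epoxy ketone to β-keto aldehyde rearrangement with ring contraction, again with inversion at C4, and it gives the keto aldehyde F2.
- Me4NBH(OAc)3 in MeCN/AcOH reduces the aldehyde first. Bound to O19, it then delivers hydride to the β face of the C3 ketone and gives the 3α,19-diol F3.
- TBSCl/imidazole silylates the primary hydroxyl group to the hydroxy silyl ether F4.
- Isovaleric anhydride/DMAP acylates the axial 3α-OH to 13.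

Step 12. Three things may go wrong: direct hydride attack at the C6 carbonyl, hydride delivery to C8, or proton exchange between enolate and ketone before triflation may erode the regiochemistry.
- The fallback sets out from 14 and comes back at 17.
- Zn/AcOH reduces the ene-dione alkene to the saturated 6,9-diketone F5 (C8 epimers, both converge).
- NaBH4 reduces only the more accessible C6 ketone from the α face to the 6β-hydroxy ketone F6.
- TESOTf/2,6-lutidine gives the TES ether F7.
- KN(SiMe3)2 then Comins' reagent enolises the C9 ketone towards C8, its only α-hydrogen, and gives the TES-protected enol triflate F8.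
- PPTS in MeOH removes the secondary TES group in the presence of the neopentyl TBS ether and gives 17.

Step 16. Oxidative addition and transmetalation at a triflate flanked by the quaternary C10 and the C8 methyl group may be slow, so that β-hydride elimination of the alkylpalladium species or hydrolysis of the triflate takes over.
- The fallback sets out from 17 and comes back at 22.
- A Heck reaction with methyl vinyl ketone (Pd(OAc)2, PPh3, Et3N, DMF) needs only a small alkene partner without β-hydrogen problems and gives the dienone F9.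
- [(PPh3)CuH]6 reduces the disubstituted C11=C12 alkene by conjugate reduction to the methyl ketone F10.
- Horner–Wadsworth–Emmons olefination with 2-(trimethylsilyl)ethyl diethylphosphonoacetate and LiN(SiMe3)2 gives 22. Alkene geometry is less well controlled here, so the Z isomer has to be separated.

Further compounds
F1 | step 8 | α,β-epoxy ketone (3-oxo, C19,C4-β-epoxide) | CC1=CC[C@H]2[C@@]3(C)O[C@H]3C(=O)CC[C@]2(C)C1=O
F2 | step 8 | keto aldehyde (3-oxo, 4α-CH3, 4β-CHO trans-decalin) | CC1=CC[C@H]2[C@@](C)(C=O)C(=O)CC[C@]2(C)C1=O
F3 | step 8 | 3α,19-diol | CC1=CC[C@H]2[C@@](C)(CO)[C@H](O)CC[C@]2(C)C1=O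
F4 | step 8 | hydroxy silyl ether (3α-OH, 19-OTBS) | CC1=CC[C@H]2[C@@](C)(CO[Si](C)(C)C(C)(C)C)[C@H](O)CC[C@]2(C)C1=O
F5 | step 12 | saturated 6,9-diketone (C8 epimers) | CC1CC(=O)[C@H]2[C@@](C)(CO[Si](C)(C)C(C)(C)C)[C@H](OC(=O)CC(C)C)CC[C@]2(C)C1=O
F6 | step 12 | 6β-hydroxy ketone (C8 epimers) | CC1C[C@@H](O)[C@H]2[C@@](C)(CO[Si](C)(C)C(C)(C)C)[C@H](OC(=O)CC(C)C)CC[C@]2(C)C1=O
F7 | step 12 | TES ether (6β-OTES, C8 epimers) | CC1C[C@@H](O[Si](CC)(CC)CC)[C@H]2[C@@](C)(CO[Si](C)(C)C(C)(C)C)[C@H](OC(=O)CC(C)C)CC[C@]2(C)C1=O
F8 | step 12 | TES-protected enol triflate | CC1=C(OS(=O)(=O)C(F)(F)F)[C@@]2(C)CC[C@@H](OC(=O)CC(C)C)[C@](C)(CO[Si](C)(C)C(C)(C)C)[C@@H]2[C@H](O[Si](CC)(CC)CC)C1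
F9 | step 16 | dienone (C9–CH=CH–COCH3, E) | CC1=C(/C=C/C(C)=O)[C@@]2(C)CC[C@@H](OC(=O)CC(C)C)[C@](C)(CO[Si](C)(C)C(C)(C)C)[C@@H]2[C@H](O)C1
F10 | step 16 | methyl ketone (C9–CH2CH2COCH3) | CC1=C(CCC(C)=O)[C@@]2(C)CC[C@@H](OC(=O)CC(C)C)[C@](C)(CO[Si](C)(C)C(C)(C)C)[C@@H]2[C@H](O)C1
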